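Remark on the chemistry: the isocoumarin is numbered O2, C1, C3, C4, C4a, C5 to C8, C8a (ring A is C4a to C8a); ring B is numbered as the benzoic acid (C1 carries the carboxyl group, C2 pentyl, C3 the ether oxygen, C4 and C6 hydroxyl); the dioxolane on the C3 ketone of fold precursor 13 is treated as a protecting group of that precursor.

## Analysis of the target

Target 18 is a diaryl ether. C8 of a 6-hydroxy-3-pentylisocoumarin (ring A fused to an enol-lactone ring) is joined through oxygen to C3 of ring B, a 4,6-dihydroxy-2-pentylbenzoic acid, which is olivetolic acid oxygenated next to its pentyl chain. There is no stereocentre, so all problems are regiochemical or concern functional-group tolerance. The ether oxygen is crowded: on ring B it lies between the pentyl chain and a hydroxyl group, on ring A next to the carbon C8a that carries the lactone carbonyl, so a late coupling of two finished arenes would be difficult. The sensitive groups are the β-resorcylic acid of ring B (it decarboxylates on heating or in strong acid), the enol lactone (opened by hydroxide and alkoxide, and its C3–C4 double bond can be hydrogenated) and three electron-rich phenols. Ring B is pentasubstituted with four different substituents in a fixed order, and ring A needs C1 and C4 on neighbouring carbons beside the ether. The strategy rests on the chain C1, C8a, C8, C7, C6, C5, C4a, C4, C3: it is unbranched, oxygenated at C1, C3, C6 and C8 and carbonyl-derived at C4a, that is a folded pentaketide carrying the pentyl group. In this chain the C8 oxygen is the enol oxygen of a β-keto ester, so C1, C8a, C8, C7 and C6 can be held as a 4-oxygenated 2-pyranone, and the ring-B phenol can be put on C8 by plain addition–elimination before either ring of the isocoumarin exists.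

## Retrosynthetic reasoning

18 from 17. The last disconnection removes three benzyl groups: the two ether benzyls on the C4 and C6 oxygens of ring B and the benzyl ester. They go last because acid 18 decarboxylates easily and because free phenols and a free acid would consume base in every carbanion step. One neutral hydrogenolysis removes all three; it must spare the C3–C4 double bond of the lactone ring. The C6 hydroxyl of ring A needs no protection because it is created in the step before.

17 from 13. In 17 the bonds O2–C1 and C8a–C4a are cut. This opens both rings of the isocoumarin and leaves one chain from C1 to C3; a cut at the ether oxygen would instead demand the coupling of two crowded arenes. The chain is stored as pyranone 13: C1, C8a, C8, C7 and C6 form a 4-aryloxy-2-pyranone, C5 and C4a are the keto arm on its 6-position, and the C3 carbonyl is a dioxolane. In the forward sense an alkoxide has to open the lactone at C1, the freed dienolate has to add through C8a to the C4a ketone, dehydrate and aromatise, and acid then has to unmask C3 and close the lactone. The C3 ketone stays masked through the basic stage on purpose. A free 1,3-diketone would be deprotonated first, would switch off C4a as electrophile, would offer C3 as a second aldol acceptor for C7, and would give a C4 carbanion able to displace the aryloxide at C8 through a six-membered transition state. The gain is two rings, the C8a–C4a bond and the whole substitution pattern of ring A in one operation, with the aryl ether already in place.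

13 from 9 and 12. The C5–C4a bond is cut. C5 is the 6-methyl carbon of pyranone 9, whose protons are vinylogously α to the lactone carbonyl; C4a arrives as the acyl carbon of Weinreb amide 12. This is the only carbon–carbon bond that joins two fragments, so the route is convergent and the whole C4a–C4–C3–pentyl piece comes in at once. The forward step must deprotonate the methyl group selectively beside the benzylic CH2 of the pentyl chain and the benzyl ester, and must acylate once without proton transfer to the more acidic product.

12 from 11 from 10. Amide 12 goes back to ester 11 and this to keto ester 10. The ketone is masked because a free β-keto ester would only be deprotonated by the carbanion of 9.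

9 from 6 and 8. The C8–O bond is cut on the pyranone side. Bromide 8 is a vinylogous acyl bromide, and the phenoxide of 6 replaces bromide by addition–elimination. The cut is made on this side because the crowded partner then acts as the nucleophile towards an sp2 carbon flanked by two CH groups, and no metal-catalysed aryl–aryl ether coupling is needed. 8 comes from 7 by exchange of hydroxyl for bromide.

6 from 4, 3, 2 and 1. The C3–O bond of ring B is traced through boronate 5 to bromide 4. The oxygen thus enters as bromine by electrophilic substitution of 3, which has two free ring positions; the one between pentyl and benzyloxy is para to the other ether. 3 comes from olivetolic acid 2 by benzylation of its three acidic groups, and 2 from olivetol 1 by ortho-carboxylation. Ring B is thereby made from a cheap resorcinol, each substituent placed by the directing effect of the two oxygens.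

## Alternatives that were turned down

Alternative 1: Ring B is disconnected between its carboxyl-bearing carbon C1 and its pentyl-bearing carbon C2. It unfolds to a 3,5,7-trioxo ester stored as 4-hydroxy-2-pyranone A2, which carries ring A as an aryloxy group on the carbon between two carbonyls; ring A is an ortho-alkynyl benzoate, a latent isocoumarin.
- Forward key step: a magnesium alkoxide in its alcohol opens A2, the active methylene of the resulting β-keto ester adds to the heptanoyl-type ketone, and dehydration gives resorcylate A1.
- For: this is the best-precedented fold of the family (free 4-hydroxyl, doubly activated nucleophilic carbon), and the ether oxygen sits on an sp3 carbon from which no addition–elimination can expel it. On the reliability of the key step it is stronger than the chosen route.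
- Against: A2 needs an ether bond between a phenol that is hydrogen-bonded to its ortho ester and a carbon flanked by two carbonyls, and the ketone that must accept the aldol is next to that substituted carbon.
- Against: A1 holds ring B as a methyl ester beside a free ortho hydroxyl; cleaving such a 2,6-disubstituted ester to an acid that decarboxylates easily is a poor last step, and two methyl esters must be told apart.
- Against: after the fold, alkyne cyclisation (six- against five-membered closure), debenzylation and ester cleavage still remain.
- Comparison: the chosen route accepts an untested fold, but it forms the isocoumarin in that same step, keeps the carboxyl group as a benzyl ester that is removed by hydrogenolysis, and ends one step after the key step.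

Alternative 2: C4a–C4 and C8a–C1 are disconnected together. Ring A is an aryne between C4a and C8a generated from silyl triflate A4, and the two carbons come from dimethyl malonate A5.
- Forward key step: fluoride sets the aryne free, the malonate carbanion adds to C4a (the aryne carbon remote from the aryloxy group), the aryl anion at C8a attacks an ester carbonyl, and opening of the four-membered ring gives homophthalate A3.
- For: the reaction type is known on oxygenated arynes, the aryloxy group directs in the needed sense, and the neutral conditions leave benzyl ester and aryl ether untouched. On precedent and on the safety of the ether it is stronger.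
- Against: A4 already contains the diaryl ether, so the crowded ether must first be made by metal-catalysed coupling of phenol 6 with a 1,3,5-trioxygenated aryl halide, followed by ortho-silylation and triflation.
- Against: malonates insert less readily than β-keto esters.
- Against: A3 has neither C3 nor the pentyl chain, so selective hydrolysis, acylation, decarboxylation and lactonisation follow, among three different ester groups.
- Comparison: the chosen route makes the ether by uncatalysed substitution and delivers C3, its pentyl chain and the lactone in the key step; it is several steps shorter.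

Alternative 3: Two bonds of ring B are disconnected, C2–C3 and C1–C6. Diene A7 supplies C3 to C6 with the finished isocoumarin on the oxygen of C3, and alkynoate A8 supplies C1 and C2 with carboxyl and pentyl.
- Forward key step: [4+2] cycloaddition, then loss of the alkoxy and silyl groups aromatises to A6.
- For: it is highly convergent, and the polarity of diene and alkynoate matches. It forms ring B with the right oxygenation and free hydroxyls without relying on an electrophilic substitution whose regiochemistry the chosen route must trust in step 3; on that point it is stronger.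
- Against: A8 has an alkyl group on its β-carbon and is a weak dienophile, and the temperatures it needs are those at which bis-silyloxy dienes lose silyl groups or decompose.
- Against: the new C2–C3 bond joins the pentyl-bearing carbon to the aryloxy-bearing diene terminus, two crowded centres.
- Against: A7 requires double enol silylation with a strong amide base beside an electrophilic enol lactone, and its precursor requires alkylation of an 8-hydroxyl that is hydrogen-bonded to the lactone carbonyl.
- Against: the isocoumarin must be complete before the key step, so the sequence is linear.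
- Comparison: the chosen route forms an unhindered bond (C8a–C4a, a CH carbon onto a ketone) under mild ionic conditions and joins the two halves by simple substitution.

Key step: step 10

## Route

Step 1
Reactants: 1 olivetol (5-pentylbenzene-1,3-diol)
Product: 2 olivetolic acid (2,4-dihydroxy-6-pentylbenzoic acid)
Conditions: MeOMgOCO2Me (2 M in DMF), 120 °C, N2; then aq. HCl, 0 °C
Reagents that add atoms: methoxymagnesium methyl carbonate, COC(=O)O[Mg]OC
Why: Kolbe–Schmitt-type ortho-carboxylation; the magnesium phenoxide delivers CO2 to the ring carbon ortho to one hydroxyl, para to the other and next to the pentyl chain, and the chelated magnesium salicylate is protected from decarboxylation until the cold acid work-up. This is the known way from 1 to 2.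

Step 2
Reactants: 2 olivetolic acid
Product: 3 benzyl 2,4-bis(benzyloxy)-6-pentylbenzoate
Conditions: BnBr (3.5 equiv), K2CO3, DMF, rt to 60 °C
Reagents that add atoms: benzyl bromide, BrCc1ccccc1
Why: Williamson O-alkylation; the carboxylate reacts first at room temperature, which blocks decarboxylation, then the 4-phenoxide, and the hydrogen-bonded 2-hydroxyl on warming.

Step 3
Reactants: 3 benzyl 2,4-bis(benzyloxy)-6-pentylbenzoate
Product: 4 benzyl 4,6-bis(benzyloxy)-3-bromo-2-pentylbenzoate
Conditions: NBS (1.05 equiv), MeCN, 0 °C to rt, dark
Reagents that add atoms: N-bromosuccinimide, O=C1CCC(=O)N1Br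
Why: Electrophilic aromatic bromination; the free position between pentyl and benzyloxy is para to one ether and ortho to the other, whereas the position between the two ethers is only ortho to both and more screened, as in resorcinol diethers, which are brominated at C4 before C2. A polar solvent in the dark avoids radical bromination of benzylic CH2 groups.

Step 4
Reactants: 4 benzyl 4,6-bis(benzyloxy)-3-bromo-2-pentylbenzoate
Product: 6 benzyl 4,6-bis(benzyloxy)-3-hydroxy-2-pentylbenzoate, via pinacol boronate 5 (not isolated)
Conditions: B2pin2, Pd2(dba)3, SPhos, KOAc, 1,4-dioxane, 100 °C; then 30% H2O2, aq. NaOH, THF, 0 °C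
Reagents that add atoms: hydrogen peroxide, OO
Why: Miyaura borylation, with a bulky biaryl phosphine because the bromide has two ortho substituents, followed in the same flask by alkaline peroxide oxidation of the C–B bond (1,2-shift of the aryl group from boron to oxygen). The benzyl ester lies between two ortho substituents and should survive brief cold hydroxide.

Step 5
Reactants: 7 4-hydroxy-6-methyl-2H-pyran-2-one
Product: 8 4-bromo-6-methyl-2H-pyran-2-one
Conditions: Bu4NBr, P2O5, PhMe, 100 °C
Reagents that add atoms: tetrabutylammonium bromide, CCCC[N+](CCCC)(CCCC)CCCC.[Br-]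
Why: Known conversion of the vinylogous acid into the vinylogous acyl bromide; P2O5 turns the 4-hydroxyl into a phosphate leaving group, which bromide displaces by addition–elimination.

Step 6
Reactants: 6 benzyl 4,6-bis(benzyloxy)-3-hydroxy-2-pentylbenzoate; 8 4-bromo-6-methyl-2H-pyran-2-one
Product: 9 benzyl 4,6-bis(benzyloxy)-3-[(6-methyl-2-oxo-2H-pyran-4-yl)oxy]-2-pentylbenzoate
Conditions: Cs2CO3, DMF, 40 °C, N2
Reagents that add atoms: none
Why: Addition–elimination of the caesium phenoxide of 6 at C4 of 8, the β-carbon of the unsaturated lactone that bears bromide; the attacked carbon is flanked by two CH groups, so the two ortho substituents of the phenoxide are tolerated. Substitution of 8 by phenols is a known reaction type.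

Step 7
Reactants: 10 methyl 3-oxooctanoate
Product: 11 methyl 2-(2-pentyl-1,3-dioxolan-2-yl)acetate
Conditions: HOCH2CH2OH, TsOH·H2O (cat.), PhMe, reflux, Dean–Stark trap
Reagents that add atoms: ethylene glycol, OCCO
Why: Acid-catalysed ketalisation with azeotropic removal of water; only the ketone of the β-keto ester reacts.

Step 8
Reactants: 11 methyl 2-(2-pentyl-1,3-dioxolan-2-yl)acetate
Product: 12 N-methoxy-N-methyl-2-(2-pentyl-1,3-dioxolan-2-yl)acetamide
Conditions: MeNHOMe·HCl, i-PrMgCl, THF, −20 to 0 °C
Reagents that add atoms: N,O-dimethylhydroxylamine hydrochloride, CNOC.Cl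
Why: Weinreb amide formation from an ester by the chloromagnesium amide of N,O-dimethylhydroxylamine; the ketal is stable to base, and the low temperature avoids enolisation of the ester with loss of the β-alkoxy group.

Step 9
Reactants: 9 benzyl 4,6-bis(benzyloxy)-3-[(6-methyl-2-oxo-2H-pyran-4-yl)oxy]-2-pentylbenzoate; 12 N-methoxy-N-methyl-2-(2-pentyl-1,3-dioxolan-2-yl)acetamide
Product: 13 benzyl 4,6-bis(benzyloxy)-3-({2-oxo-6-[2-oxo-3-(2-pentyl-1,3-dioxolan-2-yl)propyl]-2H-pyran-4-yl}oxy)-2-pentylbenzoate
Conditions: LiN(SiMe3)2 (1.05 equiv), THF, −78 °C; then 12, −78 to −40 °C; sat. aq. NH4Cl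
Reagents that add atoms: none
Why: Weinreb ketone synthesis with a vinylogous lactone enolate; the silylamide removes a proton from the 6-methyl group, as known for 4-alkoxy-6-methyl-2-pyranones, and is too weak a base for the benzylic CH2 of the pentyl chain or the benzyl ethers. The chelated tetrahedral adduct of the Weinreb amide holds the ketone back until the quench, so the more acidic product neither quenches the carbanion nor is acylated again.

Step 10
Reactants: 13 benzyl 4,6-bis(benzyloxy)-3-({2-oxo-6-[2-oxo-3-(2-pentyl-1,3-dioxolan-2-yl)propyl]-2H-pyran-4-yl}oxy)-2-pentylbenzoate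
Product: 17 benzyl 4,6-bis(benzyloxy)-3-[(6-hydroxy-1-oxo-3-pentyl-1H-isochromen-8-yl)oxy]-2-pentylbenzoate, via ring-opened methyl enoate 14 (not isolated), via dioxolane methyl benzoate 15 (not isolated), via keto methyl benzoate 16 (not isolated)
Conditions: NaOMe (3 equiv), MeOH, 0 °C to rt; AcOH, aqueous work-up; crude: TsOH·H2O, wet PhMe, 60 to 80 °C
Reagents that add atoms: water, O
Why: Proposed new method: methoxide should add to the lactone carbonyl C1 of 13 and release the C6 enolate, which is the dienolate of β-aryloxy enoate 14; its α-carbon C8a adds to the only free ketone, C4a, and loss of water followed by enolisation at C6 gives aromatic ring A of 15 with the aryl ether still on C8. The closest known reaction type is the base-induced ring opening and aldol recyclisation of 4-hydroxy-6-(2-oxoalkyl)-2-pyranones and of 3,5,7-trioxo esters to resorcylates and 6,8-dihydroxyisocoumarins; an aryl enol ether at C8 has not been carried through it. Ring A closes by a 6-(enolexo)-exo-trig aldol addition. The lactone ring closes by 6-exo-trig attack of the enol oxygen of the C3 ketone on the C1 ester, but only after the switch to acid, which removes the dioxolane (16) and drives off methanol, because an enol lactone is methanolysed by methoxide and cannot form in the basic stage. No stereocentre is created. Attack at C1 rather than addition–elimination at C8 is expected because methoxide is a hard nucleophile, C8 is screened by the two ortho substituents of ring B, and the opened chain is an electron-rich dienolate. Aldol is favoured over Claisen-type acylation of C5 by the C1 ester because that ester is a deactivated vinylogous carbonate and because a sodium, not a magnesium, counter-ion is used (magnesium enolates of β-dicarbonyl compounds are the classical partners for C-acylation); the dioxolane keeps C4 non-acidic and C3 non-electrophilic, so C4 cannot displace the aryloxide and C7 has no second aldol acceptor. The benzyl ester of ring B lies between two ortho substituents and should resist methanolysis at room temperature.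

Step 11
Reactants: 17 benzyl 4,6-bis(benzyloxy)-3-[(6-hydroxy-1-oxo-3-pentyl-1H-isochromen-8-yl)oxy]-2-pentylbenzoate
Product: 18 4,6-dihydroxy-3-[(6-hydroxy-1-oxo-3-pentyl-1H-isochromen-8-yl)oxy]-2-pentylbenzoic acid (CNP0439913.0)
Conditions: H2 (1 atm), 10% Pd/C, EtOAc, rt; stopped after uptake of 3 equiv; evaporation below 30 °C
Reagents that add atoms: none
Why: Hydrogenolysis of two aryl benzyl ethers and one benzyl ester under neutral conditions; the trisubstituted enol-lactone double bond should be reduced far more slowly than the benzylic C–O bonds, and neutral cold isolation avoids decarboxylation of the β-resorcylic acid.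

## Compound list

1 | olivetol (5-pentylbenzene-1,3-diol) | CCCCCc1cc(O)cc(O)c1 | starting material
2 | olivetolic acid (2,4-dihydroxy-6-pentylbenzoic acid) | CCCCCc1cc(O)cc(O)c1C(=O)O | intermediate
3 | benzyl 2,4-bis(benzyloxy)-6-pentylbenzoate | CCCCCc1cc(OCc2ccccc2)cc(OCc2ccccc2)c1C(=O)OCc1ccccc1 | intermediate
4 | benzyl 4,6-bis(benzyloxy)-3-bromo-2-pentylbenzoate | CCCCCc1c(Br)c(OCc2ccccc2)cc(OCc2ccccc2)c1C(=O)OCc1ccccc1 | intermediate
5 | benzyl 4,6-bis(benzyloxy)-2-pentyl-3-(4,4,5,5-tetramethyl-1,3,2-dioxaborolan-2-yl)benzoate | CCCCCc1c(B2OC(C)(C)C(C)(C)O2)c(OCc2ccccc2)cc(OCc2ccccc2)c1C(=O)OCc1ccccc1 | intermediate (not isolated)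
6 | benzyl 4,6-bis(benzyloxy)-3-hydroxy-2-pentylbenzoate | CCCCCc1c(O)c(OCc2ccccc2)cc(OCc2ccccc2)c1C(=O)OCc1ccccc1 | intermediate
7 | 4-hydroxy-6-methyl-2H-pyran-2-one | Cc1cc(O)cc(=O)o1 | starting material
8 | 4-bromo-6-methyl-2H-pyran-2-one | Cc1cc(Br)cc(=O)o1 | intermediate
9 | benzyl 4,6-bis(benzyloxy)-3-[(6-methyl-2-oxo-2H-pyran-4-yl)oxy]-2-pentylbenzoate | CCCCCc1c(Oc2cc(C)oc(=O)c2)c(OCc2ccccc2)cc(OCc2ccccc2)c1C(=O)OCc1ccccc1 | intermediate
10 | methyl 3-oxooctanoate | CCCCCC(=O)CC(=O)OC | starting material
11 | methyl 2-(2-pentyl-1,3-dioxolan-2-yl)acetate | CCCCCC1(CC(=O)OC)OCCO1 | intermediate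
12 | N-methoxy-N-methyl-2-(2-pentyl-1,3-dioxolan-2-yl)acetamide | CCCCCC1(CC(=O)N(C)OC)OCCO1 | intermediate
13 | benzyl 4,6-bis(benzyloxy)-3-({2-oxo-6-[2-oxo-3-(2-pentyl-1,3-dioxolan-2-yl)propyl]-2H-pyran-4-yl}oxy)-2-pentylbenzoate | CCCCCC1(CC(=O)Cc2cc(Oc3c(OCc4ccccc4)cc(OCc4ccccc4)c(C(=O)OCc4ccccc4)c3CCCCC)cc(=O)o2)OCCO1 | intermediate
14 | methyl (2E)-3-{4,6-bis(benzyloxy)-3-[(benzyloxy)carbonyl]-2-pentylphenoxy}-5,7-dioxo-8-(2-pentyl-1,3-dioxolan-2-yl)oct-2-enoate | COC(=O)/C=C(/Oc1c(OCc2ccccc2)cc(OCc2ccccc2)c(C(=O)OCc2ccccc2)c1CCCCC)CC(=O)CC(=O)CC1(CCCCC)OCCO1 | intermediate (not isolated)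
15 | benzyl 4,6-bis(benzyloxy)-3-{5-hydroxy-2-(methoxycarbonyl)-3-[(2-pentyl-1,3-dioxolan-2-yl)methyl]phenoxy}-2-pentylbenzoate | COC(=O)c1c(CC2(CCCCC)OCCO2)cc(O)cc1Oc1c(OCc2ccccc2)cc(OCc2ccccc2)c(C(=O)OCc2ccccc2)c1CCCCC | intermediate (not isolated)
16 | benzyl 4,6-bis(benzyloxy)-3-[5-hydroxy-2-(methoxycarbonyl)-3-(2-oxoheptyl)phenoxy]-2-pentylbenzoate | COC(=O)c1c(CC(=O)CCCCC)cc(O)cc1Oc1c(OCc2ccccc2)cc(OCc2ccccc2)c(C(=O)OCc2ccccc2)c1CCCCC | intermediate (not isolated)
17 | benzyl 4,6-bis(benzyloxy)-3-[(6-hydroxy-1-oxo-3-pentyl-1H-isochromen-8-yl)oxy]-2-pentylbenzoate | CCCCCc1cc2cc(O)cc(Oc3c(OCc4ccccc4)cc(OCc4ccccc4)c(C(=O)OCc4ccccc4)c3CCCCC)c2c(=O)o1 | intermediate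
18 | 4,6-dihydroxy-3-[(6-hydroxy-1-oxo-3-pentyl-1H-isochromen-8-yl)oxy]-2-pentylbenzoic acid (CNP0439913.0) | CCCCCc1cc2cc(O)cc(Oc3c(O)cc(O)c(C(=O)O)c3CCCCC)c2c(=O)o1 | target

## Step count and least certain steps

Total: 11 steps. Longest linear sequence: 8 steps (steps 1, 2, 3, 4, 6, 9, 10, 11, from 1 to 18).

Step 10 (key step, proposed new method). Most likely to go wrong:
- Loss of the aryl ether by addition–elimination of methoxide at C8, before or after ring opening, because an aryloxide is a better leaving group than the alkoxides for which the fold is known.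
- Diversion into Claisen-type ring closure of C5 onto the C1 ester.
- Base-induced β-elimination of the dioxolane oxygen, or incomplete lactonisation of the crowded methyl ester in the acid stage.

Fallback, by known chemistry, from 6 to 18. Commercial methyl 2,4-dihydroxy-6-methylbenzoate would be benzylated at its non-chelated hydroxyl (BnBr, K2CO3, acetone) to methyl 4-(benzyloxy)-2-hydroxy-6-methylbenzoate F1. Tf2O and pyridine would convert this into methyl 4-(benzyloxy)-2-methyl-6-{[(trifluoromethyl)sulfonyl]oxy}benzoate F2. Palladium-catalysed aryl ether coupling of F2 with 6 (Pd(OAc)2, t-BuXPhos, K3PO4, PhMe, 100 °C) would give benzyl 4,6-bis(benzyloxy)-3-[5-(benzyloxy)-2-(methoxycarbonyl)-3-methylphenoxy]-2-pentylbenzoate F3. Lateral lithiation of the ring-A methyl group (LiN(i-Pr)2, THF, −78 °C) and acylation with N-methoxy-N-methylhexanamide would give benzyl 4,6-bis(benzyloxy)-3-[5-(benzyloxy)-2-(methoxycarbonyl)-3-(2-oxoheptyl)phenoxy]-2-pentylbenzoate F4. TsOH in toluene would close this to benzyl 4,6-bis(benzyloxy)-3-{[6-(benzyloxy)-1-oxo-3-pentyl-1H-isochromen-8-yl]oxy}-2-pentylbenzoate F5. Hydrogenolysis under the conditions of step 11 would then remove four benzyl groups and give 18.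

Step 9. Most likely to go wrong: proton transfer from the α-CH2 of the amide to the carbanion, followed by loss of the ketal oxygen; competing metalation at C3 of the pyranone; or early collapse of the adduct, so that the acidic ketone quenches unreacted carbanion. Fallback from 9 and 12 to 13: 12 would be reduced (LiAlH4, THF, −40 °C) to 2-(2-pentyl-1,3-dioxolan-2-yl)acetaldehyde F6. Lithiated 9 would add to F6 in an aldol addition, which needs one equivalent of base and gives an alkoxide that cannot quench the carbanion, to give racemic benzyl 4,6-bis(benzyloxy)-3-({6-[2-hydroxy-3-(2-pentyl-1,3-dioxolan-2-yl)propyl]-2-oxo-2H-pyran-4-yl}oxy)-2-pentylbenzoate F7. Dess–Martin periodinane would oxidise F7 to 13.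

Step 4. Most likely to go wrong: slow oxidative addition at a bromide flanked by pentyl and benzyloxy, so that protodebromination takes over, or attack of hydroxide on the benzyl ester during the oxidation. Fallback from 4 to 6: direct palladium-catalysed C–O coupling with (E)-benzaldehyde oxime as hydroxide surrogate (Pd2(dba)3, t-BuXPhos, Cs2CO3, DMF, 80 °C) would give benzyl 4,6-bis(benzyloxy)-3-{[(E)-benzylideneamino]oxy}-2-pentylbenzoate F8, which loses benzonitrile under the same base and gives 6.

Step 3. Most likely to go wrong: bromination at the position between the two benzyloxy groups, or double bromination. Fallback from 1 to 4: 1 would be benzylated to 1,3-bis(benzyloxy)-5-pentylbenzene F9 and brominated twice (NBS, 2 equiv) at the two equivalent positions beside the pentyl chain to 1,5-bis(benzyloxy)-2,4-dibromo-3-pentylbenzene F10. Exchange of one bromine (n-BuLi, 1 equiv, THF, −78 °C; then CO2) would give 4,6-bis(benzyloxy)-3-bromo-2-pentylbenzoic acid F11, and benzylation of the acid (BnBr, K2CO3, DMF) gives 4. The symmetry of F10 removes the regiochemical question at the carboxylation.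

Step 11. Most likely to go wrong: saturation of the C3–C4 double bond of the enol lactone during hydrogenolysis, or decarboxylation of the product on warm or acidic isolation. Fallback from 17 to 18: non-reductive cleavage of the three benzyl groups with BCl3 and pentamethylbenzene as cation scavenger (CH2Cl2, −78 °C), which leaves the double bond untouched; no new compound is made.

## Further compounds

F1 | step 10 | methyl 4-(benzyloxy)-2-hydroxy-6-methylbenzoate | COC(=O)c1c(C)cc(OCc2ccccc2)cc1O
F2 | step 10 | methyl 4-(benzyloxy)-2-methyl-6-{[(trifluoromethyl)sulfonyl]oxy}benzoate | COC(=O)c1c(C)cc(OCc2ccccc2)cc1OS(=O)(=O)C(F)(F)F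
F3 | step 10 | benzyl 4,6-bis(benzyloxy)-3-[5-(benzyloxy)-2-(methoxycarbonyl)-3-methylphenoxy]-2-pentylbenzoate | COC(=O)c1c(C)cc(OCc2ccccc2)cc1Oc1c(OCc2ccccc2)cc(OCc2ccccc2)c(C(=O)OCc2ccccc2)c1CCCCC
F4 | step 10 | benzyl 4,6-bis(benzyloxy)-3-[5-(benzyloxy)-2-(methoxycarbonyl)-3-(2-oxoheptyl)phenoxy]-2-pentylbenzoate | COC(=O)c1c(CC(=O)CCCCC)cc(OCc2ccccc2)cc1Oc1c(OCc2ccccc2)cc(OCc2ccccc2)c(C(=O)OCc2ccccc2)c1CCCCC
F5 | step 10 | benzyl 4,6-bis(benzyloxy)-3-{[6-(benzyloxy)-1-oxo-3-pentyl-1H-isochromen-8-yl]oxy}-2-pentylbenzoate | CCCCCc1cc2cc(OCc3ccccc3)cc(Oc3c(OCc4ccccc4)cc(OCc4ccccc4)c(C(=O)OCc4ccccc4)c3CCCCC)c2c(=O)o1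
F6 | step 9 | 2-(2-pentyl-1,3-dioxolan-2-yl)acetaldehyde | CCCCCC1(CC=O)OCCO1
F7 | step 9 | benzyl 4,6-bis(benzyloxy)-3-({6-[2-hydroxy-3-(2-pentyl-1,3-dioxolan-2-yl)propyl]-2-oxo-2H-pyran-4-yl}oxy)-2-pentylbenzoate (racemic) | CCCCCC1(CC(O)Cc2cc(Oc3c(OCc4ccccc4)cc(OCc4ccccc4)c(C(=O)OCc4ccccc4)c3CCCCC)cc(=O)o2)OCCO1
F8 | step 4 | benzyl 4,6-bis(benzyloxy)-3-{[(E)-benzylideneamino]oxy}-2-pentylbenzoate | CCCCCc1c(O/N=C/c2ccccc2)c(OCc2ccccc2)cc(OCc2ccccc2)c1C(=O)OCc1ccccc1
F9 | step 3 | 1,3-bis(benzyloxy)-5-pentylbenzene | CCCCCc1cc(OCc2ccccc2)cc(OCc2ccccc2)c1
F10 | step 3 | 1,5-bis(benzyloxy)-2,4-dibromo-3-pentylbenzene | CCCCCc1c(Br)c(OCc2ccccc2)cc(OCc2ccccc2)c1Br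
F11 | step 3 | 4,6-bis(benzyloxy)-3-bromo-2-pentylbenzoic acid | CCCCCc1c(Br)c(OCc2ccccc2)cc(OCc2ccccc2)c1C(=O)O
F0 | step 11 | none | none
A1 | alternative 1 | methyl 3-[5-(benzyloxy)-3-(hept-1-yn-1-yl)-2-(methoxycarbonyl)phenoxy]-4,6-dihydroxy-2-pentylbenzoate | CCCCCC#Cc1cc(OCc2ccccc2)cc(Oc2c(O)cc(O)c(C(=O)OC)c2CCCCC)c1C(=O)OC
A2 | alternative 1 | methyl 4-(benzyloxy)-2-(hept-1-yn-1-yl)-6-{[1-(4-hydroxy-2-oxo-2H-pyran-6-yl)-2-oxoheptyl]oxy}benzoate (racemic) | CCCCCC#Cc1cc(OCc2ccccc2)cc(OC(C(=O)CCCCC)c2cc(O)cc(=O)o2)c1C(=O)OC
A3 | alternative 2 | benzyl 4,6-bis(benzyloxy)-3-[5-(benzyloxy)-2-(methoxycarbonyl)-3-(2-methoxy-2-oxoethyl)phenoxy]-2-pentylbenzoate | COC(=O)Cc1cc(OCc2ccccc2)cc(Oc2c(OCc3ccccc3)cc(OCc3ccccc3)c(C(=O)OCc3ccccc3)c2CCCCC)c1C(=O)OC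
A4 | alternative 2 | benzyl 4,6-bis(benzyloxy)-3-[5-(benzyloxy)-3-{[(trifluoromethyl)sulfonyl]oxy}-2-(trimethylsilyl)phenoxy]-2-pentylbenzoate | C[Si](C)(C)c1c(OS(=O)(=O)C(F)(F)F)cc(OCc2ccccc2)cc1Oc1c(OCc2ccccc2)cc(OCc2ccccc2)c(C(=O)OCc2ccccc2)c1CCCCC
A5 | alternative 2 | dimethyl malonate | COC(=O)CC(=O)OC
A6 | alternative 3 | benzyl 3-{[6-(benzyloxy)-1-oxo-3-pentyl-1H-isochromen-8-yl]oxy}-4,6-dihydroxy-2-pentylbenzoate | CCCCCc1cc2cc(OCc3ccccc3)cc(Oc3c(O)cc(O)c(C(=O)OCc4ccccc4)c3CCCCC)c2c(=O)o1
A7 | alternative 3 | 6-(benzyloxy)-8-{[4-methoxy-2,4-bis(trimethylsilyloxy)buta-1,3-dien-1-yl]oxy}-3-pentyl-1H-isochromen-1-one | COC(O[Si](C)(C)C)=CC(O[Si](C)(C)C)=COc1cc(OCc2ccccc2)cc2cc(CCCCC)oc(=O)c12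
A8 | alternative 3 | benzyl oct-2-ynoate | CCCCCC#CC(=O)OCc1ccccc1
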